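**Retrosynthetic overview** (target locants follow tricyclo[5.4.0.0(2,8)]undecane: cyclobutane C1–C2–C8–C7, enone C11(=O)–C10=C9, esters on C3 and C5, CMe2 = C6)
1. C6–C7 bond (seven-membered ring, formed last): iron-hydride HAT radical closure of an isopropenyl side chain onto the tosylhydrazone of a cyclobutanone, with loss of N2 so that C7 ends as CH.
2. C3–C6 chain and both esters: acetyl group on C2 + methacrolein (boron aldol), Evans–Tishchenko reduction (anti-1,3-diol, isovalerate), senecioylation; the enone comes from a silyloxy group by oxidation and alkene isomerisation.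
3. C1–C7 and C2–C8 bonds (cyclobutane and six-membered ring in one operation): intramolecular vinylketene–alkene [2+2] cycloaddition of an acyclic dienyne acid, with the alkene face controlled by the silyloxy stereocentre.
4. Acyclic acid: catalytic enantioselective vinylogous Mukaiyama aldol of the methyl senecioate dienolate with (2E)-3-methylpent-2-en-4-ynal.
5. Ring order: cyclobutane + cyclohexane together, then cycloheptane.

Assumption: the antipode of the bisphosphoramide is quoted for the facial sense stated in step 3, Ipc2BCl is defined as the antipode that gives 13, and the SMILES strings are authoritative for configuration.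

**Step 1**
Reactants: 1 methyl 3-methylbut-2-enoate
Product: 2 tert-butyl{[(1Z)-1-methoxy-3-methylbuta-1,3-dien-1-yl]oxy}dimethylsilane
Conditions: LiN(iPr)2, THF, −78 °C; tBuMe2SiCl, DMPU, −78 °C to rt
Reagents that add atoms: tert-butyl(chloro)dimethylsilane, CC(C)(C)[Si](C)(C)Cl
Why: γ-Deprotonation of the enoate gives the extended lithium dienolate, which is O-silylated to the vinylogous silyl ketene acetal (silyl dienolate formation); no stereocentre is created.

**Step 2**
Reactants: 3 (2E)-3-methylpent-2-en-4-yn-1-ol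
Product: 4 (2E)-3-methylpent-2-en-4-ynal
Conditions: MnO2, CH2Cl2, rt
Reagents that add atoms: none
Why: Chemoselective MnO2 oxidation of the allylic alcohol to the enal leaves the alkyne and the E geometry untouched.

**Step 3**
Reactants: 2 tert-butyl{[(1Z)-1-methoxy-3-methylbuta-1,3-dien-1-yl]oxy}dimethylsilane, 4 (2E)-3-methylpent-2-en-4-ynal
Product: 5 methyl (2E,5S,6E)-5-hydroxy-3,7-dimethylnona-2,6-dien-8-ynoate
Conditions: SiCl4, (S,S)-N,N′-bis[(11bS)-3,5-dimethyl-4-oxido-3,5-dihydro-4H-dinaphtho[2,1-d:1′,2′-f][1,3,2]diazaphosphepin-4-yl]-N,N′-dimethylpentane-1,5-diamine (2 mol %), iPr2NEt (10 mol %), CH2Cl2, −78 °C; then aq NaHCO3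
Reagents that add atoms: none
Why: Lewis-base-activated SiCl4 vinylogous Mukaiyama aldol: the dienolate reacts only at its γ-carbon, and the phosphoramide-bound silicon cation blocks the Re face of the aldehyde so that Si-face attack sets 5S (the new C2=C3 bond is E).

**Step 4**
Reactants: 5 methyl (2E,5S,6E)-5-hydroxy-3,7-dimethylnona-2,6-dien-8-ynoate
Product: 6 methyl (2E,5S,6E)-5-{[tert-butyl(dimethyl)silyl]oxy}-3,7-dimethylnona-2,6-dien-8-ynoate
Conditions: tBuMe2SiOTf, 2,6-lutidine, CH2Cl2, −78 to 0 °C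
Reagents that add atoms: tert-butyldimethylsilyl trifluoromethanesulfonate, CC(C)(C)[Si](C)(C)OS(=O)(=O)C(F)(F)F
Why: Standard silylation of the secondary carbinol, which must be masked before the acid is activated and which later steers the cycloaddition.

**Step 5**
Reactants: 6 methyl (2E,5S,6E)-5-{[tert-butyl(dimethyl)silyl]oxy}-3,7-dimethylnona-2,6-dien-8-ynoate
Product: 7 (2E,5S,6E)-5-{[tert-butyl(dimethyl)silyl]oxy}-3,7-dimethylnona-2,6-dien-8-ynoic acid
Conditions: LiOH, THF/MeOH/H2O, rt; then 1 M HCl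
Reagents that add atoms: lithium hydroxide, [Li+].[OH-]
Why: Saponification of the methyl ester; the silyl ether, the enyne and the stereocentre are untouched.

**Step 6**
Reactants: 7 (2E,5S,6E)-5-{[tert-butyl(dimethyl)silyl]oxy}-3,7-dimethylnona-2,6-dien-8-ynoic acid
Product: 10 (1R,4S,5R,7R)-4-{[tert-butyl(dimethyl)silyl]oxy}-7-ethynyl-7-methyl-2-methylidenebicyclo[3.1.1]heptan-6-one, via acid chloride 8 (not isolated), via vinylketene 9 (not isolated)
Conditions: (COCl)2, DMF (cat.), PhH, rt, evaporate; then slow addition to Et3N, PhMe, 110 °C (0.005 M)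
Reagents that add atoms: none
Why: Intramolecular vinylketene–alkene [2+2] cycloaddition: Et3N removes a γ-methyl proton of 8 to give vinylketene 9, whose carbonyl carbon bonds to the proximal alkene CH and whose α-carbon bonds to the methyl/ethynyl-bearing carbon (crossed mode, charge build-up at the more substituted carbon), so the cyclobutanone and the six-membered ring form at once; suprafacial addition to the E-alkene places the ethynyl group on the ketone-bridge side, and the 5S silyloxy group avoids A(1,3) strain with the cis-methyl so that one alkene face is attacked, which fixes C1, C5 and C7.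

**Step 7**
Reactants: 10 (1R,4S,5R,7R)-4-{[tert-butyl(dimethyl)silyl]oxy}-7-ethynyl-7-methyl-2-methylidenebicyclo[3.1.1]heptan-6-one
Product: 11 (1R,4S,5R,7R)-7-acetyl-4-{[tert-butyl(dimethyl)silyl]oxy}-7-methyl-2-methylidenebicyclo[3.1.1]heptan-6-one
Conditions: Ph3PAuNTf2 (2 mol %), MeOH/H2O, 50 °C
Reagents that add atoms: water, O
Why: Gold-catalysed Markovnikov hydration of the terminal alkyne gives the methyl ketone; the isolated alkene, which sits anti to the alkyne across the cyclobutane, the silyl ether and the cyclobutanone are inert to the carbophilic catalyst.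

**Step 8**
Reactants: 11 (1R,4S,5R,7R)-7-acetyl-4-{[tert-butyl(dimethyl)silyl]oxy}-7-methyl-2-methylidenebicyclo[3.1.1]heptan-6-one, 12 2-methylprop-2-enal
Product: 13 (1R,4S,5R,7R)-4-{[tert-butyl(dimethyl)silyl]oxy}-7-[(3R)-3-hydroxy-4-methylpent-4-enoyl]-7-methyl-2-methylidenebicyclo[3.1.1]heptan-6-one
Conditions: Ipc2BCl (enantiomer giving the 3R aldol), Et3N, Et2O, 0 °C; 12, −78 to −20 °C; HN(CH2CH2OH)2 work-up (no peroxide)
Reagents that add atoms: none
Why: Paterson boron aldol: the methyl ketone is the only enolisable carbonyl (the cyclobutanone α-carbons are bridgeheads), and the chiral Ipc2B enolate adds 1,2 to the Re face of methacrolein to set 3R under reagent control.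

**Step 9**
Reactants: 13 (1R,4S,5R,7R)-4-{[tert-butyl(dimethyl)silyl]oxy}-7-[(3R)-3-hydroxy-4-methylpent-4-enoyl]-7-methyl-2-methylidenebicyclo[3.1.1]heptan-6-one, 14 3-methylbutanal
Product: 15 (3R,5R)-5-[(1R,4S,5R,7R)-4-{[tert-butyl(dimethyl)silyl]oxy}-7-methyl-2-methylidene-6-oxobicyclo[3.1.1]heptan-7-yl]-5-hydroxy-2-methylpent-1-en-3-yl 3-methylbutanoate
Conditions: SmI2 (30 mol %, premixed with 14), 14 (6 equiv), THF, −10 °C
Reagents that add atoms: none
Why: Evans–Tishchenko reduction: the samarium-bound hemiacetal of 14 delivers hydride intramolecularly to the ketone through a chair-like chelate, which gives the 1,3-anti diol with the isovalerate on the original carbinol oxygen and sets the new carbinol centre R.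

**Step 10**
Reactants: 15 (3R,5R)-5-[(1R,4S,5R,7R)-4-{[tert-butyl(dimethyl)silyl]oxy}-7-methyl-2-methylidene-6-oxobicyclo[3.1.1]heptan-7-yl]-5-hydroxy-2-methylpent-1-en-3-yl 3-methylbutanoate, 16 3-methylbut-2-enoyl chloride
Product: 17 (1R,3R)-1-[(1R,4S,5R,7R)-4-{[tert-butyl(dimethyl)silyl]oxy}-7-methyl-2-methylidene-6-oxobicyclo[3.1.1]heptan-7-yl]-4-methyl-3-[(3-methylbutanoyl)oxy]pent-4-en-1-yl 3-methylbut-2-enoate
Conditions: pyridine, DMAP (cat.), CH2Cl2, 0 °C to rt
Reagents that add atoms: none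
Why: DMAP-catalysed acylation of the remaining hindered secondary alcohol; the weak base avoids deconjugation of the senecioyl group and acyl migration.

**Step 11**
Reactants: 17 (1R,3R)-1-[(1R,4S,5R,7R)-4-{[tert-butyl(dimethyl)silyl]oxy}-7-methyl-2-methylidene-6-oxobicyclo[3.1.1]heptan-7-yl]-4-methyl-3-[(3-methylbutanoyl)oxy]pent-4-en-1-yl 3-methylbut-2-enoate
Product: 18 (1R,3R)-1-[(1R,4S,5R,7R)-4-hydroxy-7-methyl-2-methylidene-6-oxobicyclo[3.1.1]heptan-7-yl]-4-methyl-3-[(3-methylbutanoyl)oxy]pent-4-en-1-yl 3-methylbut-2-enoate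
Conditions: HF·pyridine, THF, 0 °C to rt
Reagents that add atoms: none
Why: Fluoride-driven desilylation; the esters, alkenes and cyclobutanone survive buffered HF.

**Step 12**
Reactants: 18 (1R,3R)-1-[(1R,4S,5R,7R)-4-hydroxy-7-methyl-2-methylidene-6-oxobicyclo[3.1.1]heptan-7-yl]-4-methyl-3-[(3-methylbutanoyl)oxy]pent-4-en-1-yl 3-methylbut-2-enoate
Product: 20 (1R,3R)-1-[(1R,5R,7R)-4,7-dimethyl-2,6-dioxobicyclo[3.1.1]hept-3-en-7-yl]-4-methyl-3-[(3-methylbutanoyl)oxy]pent-4-en-1-yl 3-methylbut-2-enoate, via deconjugated dione 19 (not isolated)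
Conditions: Dess–Martin periodinane, CH2Cl2, rt; then Et3N, rt
Reagents that add atoms: none
Why: Dess–Martin oxidation gives the β,γ-unsaturated ketone 19, and amine-mediated γ-deprotonation/reprotonation moves the exocyclic alkene into conjugation (the thermodynamic verbenone-type enone); no nucleophile is present that could open the strained non-enolisable 1,3-dione, and no stereocentre is touched.

**Step 13**
Reactants: 20 (1R,3R)-1-[(1R,5R,7R)-4,7-dimethyl-2,6-dioxobicyclo[3.1.1]hept-3-en-7-yl]-4-methyl-3-[(3-methylbutanoyl)oxy]pent-4-en-1-yl 3-methylbut-2-enoate, 21 4-methylbenzenesulfonohydrazide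
Product: 24 (1R,2R,3R,5R,7S,8R)-2,6,6,9-tetramethyl-5-[(3-methylbutanoyl)oxy]-11-oxotricyclo[5.4.0.0(2,8)]undec-9-en-3-yl 3-methylbut-2-enoate, via tosylhydrazone 22 (not isolated), via tricyclic tosylhydrazide 23 (not isolated)
Conditions: 21, EtOH, rt; then Fe(acac)3 (30 mol %), PhSiH3, 60 °C; then NaOAc, 80 °C
Reagents that add atoms: none
Why: Proposed new method: the strained cyclobutanone condenses with 21 faster than the hindered conjugated enone; hydrogen-atom transfer from an iron hydride to the 1,1-disubstituted alkene (the enone and enoate are not HAT donors) then gives the tertiary radical, which adds 7-exo to the hydrazone carbon from the only face the tether can reach, and base-induced loss of sulfinate and N2 from the resulting alkyl hydrazide leaves C7–H, whose configuration is forced by the ring fusion; the closest known reactions are iron-hydride alkene–tosylhydrazone radical cyclisation to five- and six-membered rings and the reductive C–N cleavage of alkyl sulfonylhydrazides used in alkene hydromethylation and Caglioti-type reductions.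

**Compound list**
1 | methyl 3-methylbut-2-enoate | COC(=O)C=C(C)C | starting material
2 | tert-butyl{[(1Z)-1-methoxy-3-methylbuta-1,3-dien-1-yl]oxy}dimethylsilane | C=C(C)/C=C(/OC)O[Si](C)(C)C(C)(C)C | intermediate
3 | (2E)-3-methylpent-2-en-4-yn-1-ol | C#C/C(C)=C/CO | starting material
4 | (2E)-3-methylpent-2-en-4-ynal | C#C/C(C)=C/C=O | intermediate
5 | methyl (2E,5S,6E)-5-hydroxy-3,7-dimethylnona-2,6-dien-8-ynoate | COC(=O)/C=C(\C)C[C@H](O)/C=C(\C)C#C | intermediate
6 | methyl (2E,5S,6E)-5-{[tert-butyl(dimethyl)silyl]oxy}-3,7-dimethylnona-2,6-dien-8-ynoate | COC(=O)/C=C(\C)C[C@H](O[Si](C)(C)C(C)(C)C)/C=C(\C)C#C | intermediate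
7 | (2E,5S,6E)-5-{[tert-butyl(dimethyl)silyl]oxy}-3,7-dimethylnona-2,6-dien-8-ynoic acid | OC(=O)/C=C(\C)C[C@H](O[Si](C)(C)C(C)(C)C)/C=C(\C)C#C | intermediate
8 | (2E,5S,6E)-5-{[tert-butyl(dimethyl)silyl]oxy}-3,7-dimethylnona-2,6-dien-8-ynoyl chloride | O=C(Cl)/C=C(\C)C[C@H](O[Si](C)(C)C(C)(C)C)/C=C(\C)C#C | intermediate
9 | (5S,6E)-5-{[tert-butyl(dimethyl)silyl]oxy}-7-methyl-3-methylidenenona-1,6-dien-8-yn-1-one (vinylketene) | O=C=CC(=C)C[C@H](O[Si](C)(C)C(C)(C)C)/C=C(\C)C#C | intermediate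
10 | (1R,4S,5R,7R)-4-{[tert-butyl(dimethyl)silyl]oxy}-7-ethynyl-7-methyl-2-methylidenebicyclo[3.1.1]heptan-6-one | C#C[C@@]1(C)[C@H]2C(=O)[C@@H]1C(=C)C[C@@H]2O[Si](C)(C)C(C)(C)C | intermediate
11 | (1R,4S,5R,7R)-7-acetyl-4-{[tert-butyl(dimethyl)silyl]oxy}-7-methyl-2-methylidenebicyclo[3.1.1]heptan-6-one | CC(=O)[C@@]1(C)[C@H]2C(=O)[C@@H]1C(=C)C[C@@H]2O[Si](C)(C)C(C)(C)C | intermediate
12 | 2-methylprop-2-enal (methacrolein) | C=C(C)C=O | starting material
13 | (1R,4S,5R,7R)-4-{[tert-butyl(dimethyl)silyl]oxy}-7-[(3R)-3-hydroxy-4-methylpent-4-enoyl]-7-methyl-2-methylidenebicyclo[3.1.1]heptan-6-one | C=C(C)[C@H](O)CC(=O)[C@@]1(C)[C@H]2C(=O)[C@@H]1C(=C)C[C@@H]2O[Si](C)(C)C(C)(C)C | intermediate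
14 | 3-methylbutanal | CC(C)CC=O | starting material
15 | (3R,5R)-5-[(1R,4S,5R,7R)-4-{[tert-butyl(dimethyl)silyl]oxy}-7-methyl-2-methylidene-6-oxobicyclo[3.1.1]heptan-7-yl]-5-hydroxy-2-methylpent-1-en-3-yl 3-methylbutanoate | C=C(C)[C@H](OC(=O)CC(C)C)C[C@@H](O)[C@@]1(C)[C@H]2C(=O)[C@@H]1C(=C)C[C@@H]2O[Si](C)(C)C(C)(C)C | intermediate
16 | 3-methylbut-2-enoyl chloride | CC(C)=CC(=O)Cl | starting material
17 | (1R,3R)-1-[(1R,4S,5R,7R)-4-{[tert-butyl(dimethyl)silyl]oxy}-7-methyl-2-methylidene-6-oxobicyclo[3.1.1]heptan-7-yl]-4-methyl-3-[(3-methylbutanoyl)oxy]pent-4-en-1-yl 3-methylbut-2-enoate | C=C(C)[C@H](OC(=O)CC(C)C)C[C@@H](OC(=O)C=C(C)C)[C@@]1(C)[C@H]2C(=O)[C@@H]1C(=C)C[C@@H]2O[Si](C)(C)C(C)(C)C | intermediate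
18 | (1R,3R)-1-[(1R,4S,5R,7R)-4-hydroxy-7-methyl-2-methylidene-6-oxobicyclo[3.1.1]heptan-7-yl]-4-methyl-3-[(3-methylbutanoyl)oxy]pent-4-en-1-yl 3-methylbut-2-enoate | C=C(C)[C@H](OC(=O)CC(C)C)C[C@@H](OC(=O)C=C(C)C)[C@@]1(C)[C@H]2C(=O)[C@@H]1C(=C)C[C@@H]2O | intermediate
19 | (1R,3R)-4-methyl-1-[(1R,5R,7R)-7-methyl-4-methylidene-2,6-dioxobicyclo[3.1.1]heptan-7-yl]-3-[(3-methylbutanoyl)oxy]pent-4-en-1-yl 3-methylbut-2-enoate | C=C(C)[C@H](OC(=O)CC(C)C)C[C@@H](OC(=O)C=C(C)C)[C@@]1(C)[C@H]2C(=O)[C@@H]1C(=C)CC2=O | intermediate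
20 | (1R,3R)-1-[(1R,5R,7R)-4,7-dimethyl-2,6-dioxobicyclo[3.1.1]hept-3-en-7-yl]-4-methyl-3-[(3-methylbutanoyl)oxy]pent-4-en-1-yl 3-methylbut-2-enoate | C=C(C)[C@H](OC(=O)CC(C)C)C[C@@H](OC(=O)C=C(C)C)[C@@]1(C)[C@H]2C(=O)[C@@H]1C(C)=CC2=O | intermediate
21 | 4-methylbenzenesulfonohydrazide | Cc1ccc(cc1)S(=O)(=O)NN | starting material
22 | 6-(4-methylbenzenesulfonylhydrazone) of 20 (cyclobutanone C=O replaced by C=N–NHTs, C=N geometry not defined, all stereocentres as in 20) | C=C(C)[C@H](OC(=O)CC(C)C)C[C@@H](OC(=O)C=C(C)C)[C@@]1(C)[C@H]2C(=NNS(=O)(=O)c3ccc(C)cc3)[C@@H]1C(C)=CC2=O | intermediate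
23 | 7-[2-(4-methylbenzenesulfonyl)hydrazinyl] analogue of 24 (hydrazinyl group on C7 in place of H, on the face of the enone bridge) | CC(C)=CC(=O)O[C@@H]1C[C@@H](OC(=O)CC(C)C)C(C)(C)[C@]2(NNS(=O)(=O)c4ccc(C)cc4)[C@H]3C(=O)C=C(C)[C@@H]2[C@]31C | intermediate
24 | (1R,2R,3R,5R,7S,8R)-2,6,6,9-tetramethyl-5-[(3-methylbutanoyl)oxy]-11-oxotricyclo[5.4.0.0(2,8)]undec-9-en-3-yl 3-methylbut-2-enoate | CC(C)=CC(=O)O[C@@H]1C[C@@H](OC(=O)CC(C)C)C(C)(C)[C@@H]2[C@H]3C(=O)C=C(C)[C@@H]2[C@]31C | target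

**Totals**
Total step count: 13. Longest linear sequence: 12 steps (3 → 4 → 5 → 6 → 7 → 10 → 11 → 13 → 15 → 17 → 18 → 20 → 24).

**Three steps most likely to fail**

Step 6 (vinylketene [2+2]). The risks are γ-deprotonation at the methylene next to the silyloxy carbon instead of the methyl, loss of silanolate, and a sluggish enyne ketenophile. The fallback sets out from 6. Kinetic deconjugation (LiN(iPr)2, THF–DMPU, −78 °C, then AcOH) gives methyl (5S,6E)-5-{[tert-butyl(dimethyl)silyl]oxy}-7-methyl-3-methylidenenon-6-en-8-ynoate F1. Hydrolysis with Me3SnOH gives (5S,6E)-5-{[tert-butyl(dimethyl)silyl]oxy}-7-methyl-3-methylidenenon-6-en-8-ynoic acid F2, and oxalyl chloride gives (5S,6E)-5-{[tert-butyl(dimethyl)silyl]oxy}-7-methyl-3-methylidenenon-6-en-8-ynoyl chloride F3. Simple α-deprotonation of this β,γ-unsaturated acid chloride with Et3N generates the same vinylketene regiospecifically and at lower temperature, so the route is rejoined at 9 and continues to 10.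

Step 8 (boron aldol). The risks are low facial selectivity with a methyl ketone on a quaternary carbon and attack of the boron enolate on the nearby cyclobutanone. The fallback sets out from 11. Me3SiOTf/Et3N gives the silyl enol ether (1R,4S,5R,7R)-4-{[tert-butyl(dimethyl)silyl]oxy}-7-methyl-2-methylidene-7-[1-(trimethylsilyloxy)ethenyl]bicyclo[3.1.1]heptan-6-one F4. An open-transition-state Mukaiyama aldol with 12 follows, promoted by the N-tosyltryptophan-derived B-butyl-1,3,2-oxazaborolidin-5-one, which activates only the aldehyde and leaves the enol ether inert toward the ketone. After desilylation on work-up the route is rejoined at 13.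

Step 13 (radical ring closure and loss of nitrogen). The risks are a slow 7-exo addition to a hindered C=N carbon, simple reduction of the alkene, and incomplete C–N cleavage. The fallback sets out from 20. The same iron-hydride HAT radical (Fe(acac)3, PhSiH3, EtOH/ethylene glycol, 60 °C) is closed directly onto the cyclobutanone carbonyl, a known ketone-acceptor cyclisation, giving the tertiary cyclobutanol (7-hydroxy analogue of 24, hydroxyl on the face of the enone bridge) F5. Methyl chlorooxoacetate/DMAP/pyridine converts it into its methyl oxalate (7-[(methoxyoxalyl)oxy] analogue of 24) F6, and Bu3SnH/AIBN in PhMe at 110 °C removes the oxygen by radical deoxygenation, so the route is rejoined at 24.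

**Further compounds**
F1 | step 6 | methyl (5S,6E)-5-{[tert-butyl(dimethyl)silyl]oxy}-7-methyl-3-methylidenenon-6-en-8-ynoate | COC(=O)CC(=C)C[C@H](O[Si](C)(C)C(C)(C)C)/C=C(\C)C#C
F2 | step 6 | (5S,6E)-5-{[tert-butyl(dimethyl)silyl]oxy}-7-methyl-3-methylidenenon-6-en-8-ynoic acid | OC(=O)CC(=C)C[C@H](O[Si](C)(C)C(C)(C)C)/C=C(\C)C#C
F3 | step 6 | (5S,6E)-5-{[tert-butyl(dimethyl)silyl]oxy}-7-methyl-3-methylidenenon-6-en-8-ynoyl chloride | O=C(Cl)CC(=C)C[C@H](O[Si](C)(C)C(C)(C)C)/C=C(\C)C#C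
F4 | step 8 | (1R,4S,5R,7R)-4-{[tert-butyl(dimethyl)silyl]oxy}-7-methyl-2-methylidene-7-[1-(trimethylsilyloxy)ethenyl]bicyclo[3.1.1]heptan-6-one | C=C(O[Si](C)(C)C)[C@@]1(C)[C@H]2C(=O)[C@@H]1C(=C)C[C@@H]2O[Si](C)(C)C(C)(C)C
F5 | step 13 | 7-hydroxy analogue of 24 (tertiary cyclobutanol, hydroxyl on the face of the enone bridge) | CC(C)=CC(=O)O[C@@H]1C[C@@H](OC(=O)CC(C)C)C(C)(C)[C@]2(O)[C@H]3C(=O)C=C(C)[C@@H]2[C@]31C
F6 | step 13 | 7-[(methoxyoxalyl)oxy] analogue of 24 (methyl oxalate of F5) | CC(C)=CC(=O)O[C@@H]1C[C@@H](OC(=O)CC(C)C)C(C)(C)[C@]2(OC(=O)C(=O)OC)[C@H]3C(=O)C=C(C)[C@@H]2[C@]31C
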